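The route builds ring A of flavone unit 1 onto ring B of unit 2 instead of coupling two arenes. Ring A carries oxygen on C5, C7 and C8a and the C2' carbon of the other unit on C8, which is the pattern of an enolised 2-aryl-1,3,5-triketone. In one operation the benzylic carbon (C8) of a linear 6-aryl-3,5-dioxohexanoate attacks its own ester carbonyl (C7), closes the ring and aromatises with the biaryl bond in place. Precursor 5 is this chain with the chain C3 carbonyl masked as a methyl enol ether. No polyanion forms, pyrone formation stays reversible, and O5 emerges protected, so the later acetyl group can only sit beside one hydroxyl flanking C8.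

Key step: step 3

Assumption: the SMILES fixes no configuration at the hindered C8–C2' axis and the target has no stereocentre, so the axis is not controlled (racemic if rotation is slow). The only stereodescriptors in the route are the E double bonds of 2, 5 and 11. Chain atoms of 5 are numbered C1 (ester) to C6 (benzylic).

Step 1
Reactants: 1 methyl acetoacetate
Product: 2 methyl (E)-3-methoxybut-2-enoate
Conditions: HC(OMe)3 (1.1 equiv), H2SO4 (cat.), MeOH, rt → 50 °C; distillation
Reagents that add atoms: trimethyl orthoformate, COC(OC)OC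
Why: Acid-catalysed ketalisation of the ketone by the orthoester followed by loss of methanol gives the conjugated enol ether, and equilibration settles on the (E)-isomer, in which the ester is cis to the methyl group.

Step 2
Reactants: 3 2-bromo-5-methoxyphenylacetic acid; 2 methyl (E)-3-methoxybut-2-enoate
Product: 5 methyl (2E)-6-(2-bromo-5-methoxyphenyl)-3-methoxy-5-oxohex-2-enoate, via acyl imidazolide 4 (not isolated)
Conditions: 3, 1,1'-carbonyldiimidazole (1.05 equiv), THF, rt; added to 2 (3.3 equiv)/LDA (3.2 equiv), THF, −78 → −40 °C; AcOH quench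
Reagents that add atoms: none
Why: This is a vinylogous Claisen acylation in which the lithium dienolate of the β-methoxy enoate, like that of the closely related 2,2,6-trimethyl-1,3-dioxin-4-one, should take up the acyl donor at the γ-carbon because only that keeps the push-pull β-methoxyacrylate intact, while the surplus dienolate absorbs the imidazole N–H and the acidic C4–H of 5 and no free amide base meets the aryl bromide.

Step 3
Reactants: 5 methyl (2E)-6-(2-bromo-5-methoxyphenyl)-3-methoxy-5-oxohex-2-enoate
Product: 7 2-(2-bromo-5-methoxyphenyl)-5-methoxybenzene-1,3-diol, via cyclohexenedione tautomer 6 (not isolated)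
Conditions: NaOMe (4 equiv), dry MeOH, reflux, Ar; then 1 M HCl
Reagents that add atoms: none
Why: Methoxide equilibrates the enolates of the C5 ketone; the one at benzylic C6, stabilised by the aryl ring, adds to the ester carbonyl C1, methoxide leaves, and dione 6 enolises at once to the resorcinol, whose deprotonation makes the sequence irreversible. The reaction type is the intramolecular Claisen cyclisation that turns 6-aryl-5-oxohexanoates into 2-arylcyclohexane-1,3-diones and 3-methoxy-5-oxohex-2-enoates into phloroglucinol monomethyl ethers. The single ring closes in the allowed 6-(enolendo)-exo-trig mode, helped by the (E)-enol ether that holds C1 and C4 cis on C2=C3, and no stereocentre remains because the sp3 carbon of 6 is lost on aromatisation. The selectivity needed is C- over O-acylation: attack through the C5 enolate oxygen gives a neutral 4-methoxy-2-pyrone that has no acidic hydroxyl and is reopened by methoxide to 5, whereas the unmasked triketide would rest as an unreactive polyanion or as the inert 4-hydroxypyrone anion. The more acidic C4 position cannot interfere, since it could only close a four-membered ring. The enol ether methyl ends on the oxygen para to the aryl group (future O5), and the two hydroxyls flanking C8 are equivalent, so the new bond is C7–C8 whichever of them later becomes O1.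

Step 4
Reactants: 7 2-(2-bromo-5-methoxyphenyl)-5-methoxybenzene-1,3-diol
Product: 8 1-[3-(2-bromo-5-methoxyphenyl)-2,4-dihydroxy-6-methoxyphenyl]ethan-1-one
Conditions: AcOH, BF3·OEt2 (excess), 80 °C; aq. NaOAc
Reagents that add atoms: acetic acid, CC(=O)O
Why: In this Friedel–Crafts C-acylation the two open positions of the resorcinol ring are symmetry-equivalent and far more nucleophilic than the bromoanisole ring, so one ketone should form in which the only hydroxyl ortho to the acetyl group is the one next to C8, which fixes O1 and the 8-aryl (not 6-aryl) flavone.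

Step 5
Reactants: 8 1-[3-(2-bromo-5-methoxyphenyl)-2,4-dihydroxy-6-methoxyphenyl]ethan-1-one
Product: 9 1-[4-(benzyloxy)-3-(2-bromo-5-methoxyphenyl)-2-hydroxy-6-methoxyphenyl]ethan-1-one
Conditions: BnBr (1.05 equiv), K2CO3 (1.3 equiv), acetone, reflux
Reagents that add atoms: benzyl bromide, BrCc1ccccc1
Why: In this Williamson etherification the 4-hydroxyl, para to the acetyl group, is the more acidic and is not chelated, whereas the 2-hydroxyl is hydrogen-bonded to the ketone and walled in by acetyl and aryl groups, so weak base and one equivalent of halide should alkylate O7 only.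

Step 6
Reactants: 9 1-[4-(benzyloxy)-3-(2-bromo-5-methoxyphenyl)-2-hydroxy-6-methoxyphenyl]ethan-1-one; 10 4-methoxybenzaldehyde
Product: 11 (2E)-1-[4-(benzyloxy)-3-(2-bromo-5-methoxyphenyl)-2-hydroxy-6-methoxyphenyl]-3-(4-methoxyphenyl)prop-2-en-1-one
Conditions: 10 (1.3 equiv), KOH (10 equiv), EtOH, rt → 40 °C; 1 M HCl
Reagents that add atoms: none
Why: This is a Claisen–Schmidt condensation of a methyl ketone with a non-enolisable aldehyde, routine for 2-hydroxy-4,6-dialkoxyacetophenones, in which E1cB loss of water gives the more stable (E)-enone.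

Step 7
Reactants: 11 (2E)-1-[4-(benzyloxy)-3-(2-bromo-5-methoxyphenyl)-2-hydroxy-6-methoxyphenyl]-3-(4-methoxyphenyl)prop-2-en-1-one
Product: 12 7-(benzyloxy)-8-(2-bromo-5-methoxyphenyl)-5-methoxy-2-(4-methoxyphenyl)-4H-chromen-4-one
Conditions: I2 (10 mol %), DMSO, 130 °C
Reagents that add atoms: none
Why: This iodine-catalysed oxidative cyclisation of a 2'-hydroxychalcone proceeds by oxa-Michael closure, α-iodination and loss of HI, with DMSO regenerating iodine, and it can engage only the single free hydroxyl, while the aryl bromide and the ethers are spectators.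

Step 8
Reactants: 13 2',4',6'-trihydroxyacetophenone
Product: 14 1-[2,4-bis(benzyloxy)-6-hydroxyphenyl]ethan-1-one
Conditions: BnBr (2.1 equiv), K2CO3 (2.3 equiv), DMF, rt → 50 °C
Reagents that add atoms: benzyl bromide, BrCc1ccccc1
Why: This Williamson etherification should stop after two alkylations because the last hydroxyl stays locked in the hydrogen bond to the ketone.

Step 9
Reactants: 12 7-(benzyloxy)-8-(2-bromo-5-methoxyphenyl)-5-methoxy-2-(4-methoxyphenyl)-4H-chromen-4-one; 14 1-[2,4-bis(benzyloxy)-6-hydroxyphenyl]ethan-1-one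
Product: 15 2-acetyl-3,5-bis(benzyloxy)phenyl 2-[7-(benzyloxy)-5-methoxy-2-(4-methoxyphenyl)-4-oxo-4H-chromen-8-yl]-4-methoxybenzoate
Conditions: Pd(OAc)2 (5 mol %), Xantphos (4,5-bis(diphenylphosphino)-9,9-dimethylxanthene, 10 mol %), CO (5 bar), Et3N (3 equiv), 14 (1.5 equiv), toluene, 100 °C
Reagents that add atoms: carbon monoxide, [C-]#[O+]
Why: This palladium-catalysed carbonylative esterification runs by oxidative addition of zerovalent palladium into C–Br, CO insertion and capture of the acyl palladium by the phenol, the same opening events as in the known carbonylative flavone synthesis from aryl bromides and 2-hydroxyacetophenones, and 12 offers no free hydroxyl that could intercept the acyl group.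

Step 10
Reactants: 15 2-acetyl-3,5-bis(benzyloxy)phenyl 2-[7-(benzyloxy)-5-methoxy-2-(4-methoxyphenyl)-4-oxo-4H-chromen-8-yl]-4-methoxybenzoate
Product: 17 7-(benzyloxy)-8-{2-[5,7-bis(benzyloxy)-4-oxo-4H-chromen-2-yl]-5-methoxyphenyl}-5-methoxy-2-(4-methoxyphenyl)-4H-chromen-4-one, via 1,3-diketone 16 (not isolated)
Conditions: KOtBu (3 equiv), THF, 0 °C → rt; 1 M HCl; crude 16, p-TsOH·H2O (cat.), toluene, reflux
Reagents that add atoms: none
Why: A Baker–Venkataraman rearrangement (intramolecular acyl transfer from oxygen to the acetyl enolate) is followed by acid cyclodehydration, and because O7 of unit 1 is benzylated the liberated phenol of unit 2 is the only nucleophile that can close onto the aryl ketone.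

Step 11
Reactants: 17 7-(benzyloxy)-8-{2-[5,7-bis(benzyloxy)-4-oxo-4H-chromen-2-yl]-5-methoxyphenyl}-5-methoxy-2-(4-methoxyphenyl)-4H-chromen-4-one
Product: 18 8-[2-(5,7-dihydroxy-4-oxo-4H-chromen-2-yl)-5-methoxyphenyl]-5,7-dihydroxy-2-(4-methoxyphenyl)-4H-chromen-4-one (CNP0394081.0)
Conditions: BCl3 (12 equiv), pentamethylbenzene (10 equiv), CH2Cl2, −78 °C → rt; MeOH, then H2O
Reagents that add atoms: none
Why: In this Lewis-acid ether cleavage the three benzyl ethers ionise and the cation is trapped by pentamethylbenzene, the 5-methoxy group of unit 1 is cleaved through its boron chelate with the C4 carbonyl, and the two unchelated anisole-type ethers should resist BCl3 at this temperature.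

Compound list
1 | methyl acetoacetate | COC(=O)CC(C)=O | starting material
2 | methyl (E)-3-methoxybut-2-enoate | COC(=O)/C=C(/OC)C | intermediate
3 | 2-bromo-5-methoxyphenylacetic acid | COc1ccc(Br)c(CC(=O)O)c1 | starting material
4 | 2-(2-bromo-5-methoxyphenyl)-1-(1H-imidazol-1-yl)ethan-1-one | COc1ccc(Br)c(CC(=O)n2ccnc2)c1 | intermediate
5 | methyl (2E)-6-(2-bromo-5-methoxyphenyl)-3-methoxy-5-oxohex-2-enoate | COC(=O)/C=C(/OC)CC(=O)Cc1cc(OC)ccc1Br | intermediate
6 | 2-(2-bromo-5-methoxyphenyl)-5-methoxycyclohex-4-ene-1,3-dione | COC1=CC(=O)C(c2cc(OC)ccc2Br)C(=O)C1 | intermediate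
7 | 2-(2-bromo-5-methoxyphenyl)-5-methoxybenzene-1,3-diol | COc1ccc(Br)c(-c2c(O)cc(OC)cc2O)c1 | intermediate
8 | 1-[3-(2-bromo-5-methoxyphenyl)-2,4-dihydroxy-6-methoxyphenyl]ethan-1-one | CC(=O)c1c(OC)cc(O)c(-c2cc(OC)ccc2Br)c1O | intermediate
9 | 1-[4-(benzyloxy)-3-(2-bromo-5-methoxyphenyl)-2-hydroxy-6-methoxyphenyl]ethan-1-one | CC(=O)c1c(OC)cc(OCc2ccccc2)c(-c2cc(OC)ccc2Br)c1O | intermediate
10 | 4-methoxybenzaldehyde | COc1ccc(C=O)cc1 | starting material
11 | (2E)-1-[4-(benzyloxy)-3-(2-bromo-5-methoxyphenyl)-2-hydroxy-6-methoxyphenyl]-3-(4-methoxyphenyl)prop-2-en-1-one | COc1ccc(/C=C/C(=O)c2c(OC)cc(OCc3ccccc3)c(-c3cc(OC)ccc3Br)c2O)cc1 | intermediate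
12 | 7-(benzyloxy)-8-(2-bromo-5-methoxyphenyl)-5-methoxy-2-(4-methoxyphenyl)-4H-chromen-4-one | COc1ccc(-c2cc(=O)c3c(OC)cc(OCc4ccccc4)c(-c4cc(OC)ccc4Br)c3o2)cc1 | intermediate
13 | 2',4',6'-trihydroxyacetophenone | CC(=O)c1c(O)cc(O)cc1O | starting material
14 | 1-[2,4-bis(benzyloxy)-6-hydroxyphenyl]ethan-1-one | CC(=O)c1c(O)cc(OCc2ccccc2)cc1OCc1ccccc1 | intermediate
15 | 2-acetyl-3,5-bis(benzyloxy)phenyl 2-[7-(benzyloxy)-5-methoxy-2-(4-methoxyphenyl)-4-oxo-4H-chromen-8-yl]-4-methoxybenzoate | COc1ccc(-c2cc(=O)c3c(OC)cc(OCc4ccccc4)c(-c4cc(OC)ccc4C(=O)Oc4cc(OCc5ccccc5)cc(OCc5ccccc5)c4C(C)=O)c3o2)cc1 | intermediate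
16 | 1-[2,4-bis(benzyloxy)-6-hydroxyphenyl]-3-{2-[7-(benzyloxy)-5-methoxy-2-(4-methoxyphenyl)-4-oxo-4H-chromen-8-yl]-4-methoxyphenyl}propane-1,3-dione | COc1ccc(-c2cc(=O)c3c(OC)cc(OCc4ccccc4)c(-c4cc(OC)ccc4C(=O)CC(=O)c4c(O)cc(OCc5ccccc5)cc4OCc4ccccc4)c3o2)cc1 | intermediate
17 | 7-(benzyloxy)-8-{2-[5,7-bis(benzyloxy)-4-oxo-4H-chromen-2-yl]-5-methoxyphenyl}-5-methoxy-2-(4-methoxyphenyl)-4H-chromen-4-one | COc1ccc(-c2cc(=O)c3c(OC)cc(OCc4ccccc4)c(-c4cc(OC)ccc4-c4cc(=O)c5c(OCc6ccccc6)cc(OCc6ccccc6)cc5o4)c3o2)cc1 | intermediate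
18 | 8-[2-(5,7-dihydroxy-4-oxo-4H-chromen-2-yl)-5-methoxyphenyl]-5,7-dihydroxy-2-(4-methoxyphenyl)-4H-chromen-4-one (CNP0394081.0) | COc1ccc(-c2cc(=O)c3c(O)cc(O)c(-c4cc(OC)ccc4-c4cc(=O)c5c(O)cc(O)cc5o4)c3o2)cc1 | target

Total step count: 11.
Longest linear sequence: 10 steps (1 → 2 → 5 → 7 → 8 → 9 → 11 → 12 → 15 → 17 → 18). Step 8 is the only side branch.

Steps most likely to fail

1. Step 3. Closure through the enolate oxygen and retro-Claisen cleavage by methoxide at the C5 ketone may outrun the slower C-acylation, because the productive benzylic enolate is only a minor partner of the C4 dienolate. The fallback gives up ring construction and makes the C8–C2' bond by cross-coupling on a preformed ring A. It sets out from 13. One equivalent of BnBr with K2CO3 in acetone alkylates the unchelated hydroxyl to give 1-[4-(benzyloxy)-2,6-dihydroxyphenyl]ethan-1-one F1. One equivalent of Me2SO4 with K2CO3 then gives 1-[4-(benzyloxy)-2-hydroxy-6-methoxyphenyl]ethan-1-one F2. N-iodosuccinimide with catalytic CF3CO2H in MeCN iodinates ortho to the free hydroxyl to give 1-[4-(benzyloxy)-2-hydroxy-3-iodo-6-methoxyphenyl]ethan-1-one F3. Suzuki–Miyaura coupling of F3 with commercial (2-bromo-5-methoxyphenyl)boronic acid (Pd(PPh3)4, aq. K2CO3, dioxane, 80 °C), in which C–I reacts ahead of C–Br, comes back to the route at 9.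

2. Step 2. The dienolate may attack through its α-carbon, or proton transfer from the benzylic CH2 of 4 to the dienolate may erode the acylation. Premature closure of 5 to its methoxypyrone is harmless, since step 3 reopens it. The fallback uses a nucleophile with only one reactive carbon and introduces the enol ether through the pyrone. It sets out from 3 (activated as 4) and 1. The dianion of 1 (NaH, then n-BuLi, THF, 0 °C) is acylated by 4 at its terminal carbon to give methyl 6-(2-bromo-5-methoxyphenyl)-3,5-dioxohexanoate F4. DBU in toluene at reflux lactonises this to 6-(2-bromo-5-methoxybenzyl)-4-hydroxy-2H-pyran-2-one F5. Me2SO4 with K2CO3 in acetone gives 6-(2-bromo-5-methoxybenzyl)-4-methoxy-2H-pyran-2-one F6. Under the NaOMe/MeOH of step 3, methoxide opens F6 at the lactone carbonyl, so the fallback comes back to the route at 5, formed in the flask with the required (E)-geometry.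

3. Step 9. Oxidative addition into the electron-rich, ortho-blocked C–Br bond may be slow, and capture of the crowded acyl palladium by a chelated phenol may also be slow, leaving hydrodebromination as the main outlet. The fallback replaces the bulky oxygen nucleophile by hydride and builds unit 2 by the aldol and oxidative cyclisation pair already used for unit 1. It sets out from 12. Reductive carbonylation (Pd(OAc)2, di(1-adamantyl)-n-butylphosphine, TMEDA, CO/H2 5 bar, toluene, 100 °C) gives 2-[7-(benzyloxy)-5-methoxy-2-(4-methoxyphenyl)-4-oxo-4H-chromen-8-yl]-4-methoxybenzaldehyde F7. Claisen–Schmidt condensation with 14 (KOH, EtOH, rt) gives (2E)-1-[2,4-bis(benzyloxy)-6-hydroxyphenyl]-3-{2-[7-(benzyloxy)-5-methoxy-2-(4-methoxyphenyl)-4-oxo-4H-chromen-8-yl]-4-methoxyphenyl}prop-2-en-1-one F8. Catalytic I2 in DMSO at 130 °C then closes the second pyranone, and the fallback comes back to the route at 17, bypassing 15 and 16.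

Further compounds
F1 | step 3 | 1-[4-(benzyloxy)-2,6-dihydroxyphenyl]ethan-1-one | CC(=O)c1c(O)cc(OCc2ccccc2)cc1O
F2 | step 3 | 1-[4-(benzyloxy)-2-hydroxy-6-methoxyphenyl]ethan-1-one | CC(=O)c1c(O)cc(OCc2ccccc2)cc1OC
F3 | step 3 | 1-[4-(benzyloxy)-2-hydroxy-3-iodo-6-methoxyphenyl]ethan-1-one | CC(=O)c1c(OC)cc(OCc2ccccc2)c(I)c1O
F4 | step 2 | methyl 6-(2-bromo-5-methoxyphenyl)-3,5-dioxohexanoate | COC(=O)CC(=O)CC(=O)Cc1cc(OC)ccc1Br
F5 | step 2 | 6-(2-bromo-5-methoxybenzyl)-4-hydroxy-2H-pyran-2-one | O=c1cc(O)cc(Cc2cc(OC)ccc2Br)o1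
F6 | step 2 | 6-(2-bromo-5-methoxybenzyl)-4-methoxy-2H-pyran-2-one | COc1cc(Cc2cc(OC)ccc2Br)oc(=O)c1
F7 | step 9 | 2-[7-(benzyloxy)-5-methoxy-2-(4-methoxyphenyl)-4-oxo-4H-chromen-8-yl]-4-methoxybenzaldehyde | COc1ccc(-c2cc(=O)c3c(OC)cc(OCc4ccccc4)c(-c4cc(OC)ccc4C=O)c3o2)cc1
F8 | step 9 | (2E)-1-[2,4-bis(benzyloxy)-6-hydroxyphenyl]-3-{2-[7-(benzyloxy)-5-methoxy-2-(4-methoxyphenyl)-4-oxo-4H-chromen-8-yl]-4-methoxyphenyl}prop-2-en-1-one | COc1ccc(-c2cc(=O)c3c(OC)cc(OCc4ccccc4)c(-c4cc(OC)ccc4/C=C/C(=O)c4c(O)cc(OCc5ccccc5)cc4OCc4ccccc4)c3o2)cc1
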